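**Slow feed.** Slow addition looks harmless to you, but I wouldn't bet on it: in these runs the second end groups seem to run on a clock of their own.

| flask | first end groups | second end groups | remark | time |
|---|---|---|---|---|
| elm | 10 mM | 9 mM | run made earlier |  |
| alder | 5 mM | 9 mM | run made earlier |  |
| epsilon | 10 mM (in portions, 4, over 1.0 min) | 9.00 mM | first portion at the start, last at 1.0 min | 2.5 min |
| zeta | 10 mM | 9.00 mM (fed, over 1.0 min) | all else is in the flask from the start; the feed brings no volume worth counting | 2.5 min |
| delta | 10 mM (fed, over 6.0 s) | 9.00 mM | all else is in the flask from the start; the feed brings no volume worth counting | 2.5 min |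
| gamma | 10 mM (fed, over 1.0 min) | 9.00 mM | all else is in the flask from the start; the feed brings no volume worth counting | 2.5 min |
| alpha | 10 mM | 9.00 mM | everything together at the start | 2.5 min |

- elm (time / s: side product / %, links / %, first end groups / %): 10.0: 19, 22, 59; 20.0: 40, 21, 42; 30.0: 48, 15, 33; 50.0: 63, 10, 31; 60.0: 69, 7, 26; 90.0: 74, 3, 22
- alder (time / s: side product / %, links / %, first end groups / %): 10.0: 10, 30, 57; 15.0: 18, 33, 50; 25.0: 29, 31, 37; 30.0: 36, 31, 35

(each reading ± 1.5 percentage points)

1. the flask that comes out highest in amount of side product, in percent of the first end groups charged; "all alike" if 1.5 percentage points covers them all (epsilon / zeta / delta / gamma / alpha / all alike)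
2. amount of side product at the end, in percent of the first end groups charged, epsilon
3. amount of side product at the end, in percent of the first end groups charged, zeta
4. amount of side product at the end, in percent of the first end groups charged, delta
5. amount of side product at the end, in percent of the first end groups charged, gamma
6. amount of side product at the end, in percent of the first end groups charged, alpha

- in percentages every species weighs as the first end groups in it: one side product counts as two
- the earlier runs were read with a standard deviation of 1.5 percentage points

**Uptake stalls.** Call uptake the links plus half the side product, since each holds one taken-up second end group. In elm, uptake reads 41.0% at 20.0 s and 40.0% at 90.0 s, which is 4.00 mM of 9 mM charged, though 42% of the first end groups stood free at 20.0 s. So I take the second end groups to be lost otherwise, at a first-order rate κ, beside uptake at k·A, where A is free first end groups.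

**Crossover concentration.** The uptake share is then s = A/(A + m), a selectivity factor with m = κ/k. Each uptake finally costs two first end groups, so on this picture, once the second end groups are used up, first end groups consumed plus m·ln(charged/left) equal twice the second end groups charged. Elm's last reading, counting one more loss per link, leaves 19.0% of the first end groups. That reading gives the crossover concentration, the A at which both ways are equal: m = 5.96 mM.

**The clock.** Missing uptake in elm falls from 40.0% to 8.5 points in 10.0 s, a rate of 0.155 s⁻¹. I take that rate as k·A + κ, so with a mean A of 7.95 mM I read κ as 0.0664 s⁻¹, a half-life of 10.4 s.

**My numbers.** The balance doesn't ask when the second end groups arrive, so I put alpha and zeta both near 81.0% and can't part them. I reckon delta loses 18.1% of its second end groups during half its feed, giving 66.4%. Epsilon starts at A = 2.50 mM, so s = 0.295 and roughly 53.2%. Gamma has fed 1.74 mM after one half-life, so s = 0.226 and roughly 40.7%.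

**The forecast.** It names alpha: epsilon 80.5%, zeta 80.5%, delta 82.5%, gamma 80%, alpha 83%, holding that “A one-minute addition costs about 30 s of effective reaction time”. For gamma, mine is lower.

**The flasks.** Epsilon gives 37.4%, zeta 74.1%, delta 70.0%, gamma 29.8% and alpha 78.0%, so alpha stands highest.

    first end groups + links → side product (k = 8.50 L mol⁻¹ s⁻¹)
    released group → by-product carried off (k = 0.00640 s⁻¹)
    first end groups + second end groups ⇌ links + released group (K = 11.0, k = 7.80 L mol⁻¹ s⁻¹)
    second end groups → decomposed reagent (k = 0.0600 s⁻¹)

**Same reckoning.** Gamma's 29.8% means a whole-run share of 0.166 against the 0.226 I applied to its whole run. A neighbour of alpha with 2.2 mM of second end groups starts at A = 10 mM, where s = 0.627, and that share held throughout gives about 27.6% side product. That neighbour of alpha ends at 23.8% side product, with 76.2% of its first end groups left.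

The data were computed from invented constants; the scatter is artificial.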